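- Slowness here isn't a long time constant. G feeds on itself (autocatalysis), so a slow first step seeds a growth that is invisible for hours and then takes over.

| flask | L | temperature | remark | time |
|---|---|---|---|---|
| south-west | 2.9 M | 25 °C | run made earlier |  |
| north-west | 2.9 M | 50 °C | run made earlier |  |
| noon | 2.1 M | 70 °C |  | 15 h |
| spring | 2.1 M | 30 °C |  | 15 h |
| dawn | 2.1 M | 50 °C |  | 15 h |

| south-west: time / h | south-west: G / % | north-west: time / h | north-west: G / % |
|---|---|---|---|
| 40.0 | 0 | 10.0 | 0 |
| 72.0 | 1 | 20.0 | 6 |
| 96.0 | 0 | 25.0 | 14 |
| 144 | 1 | 40.0 | 39 |
| 192 | 0 | 60.0 | 56 |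

(each reading ± 1.5 percentage points)

- percentages count the L that a species holds: one X counts as two
- what was read earlier has a scatter of 1.5 percentage points, one standard deviation
- on the list of suspects stand: L + G -> 2 G; L -> G; 2 L -> X

* which flask leads in amount of G, in percent of the L charged ("all alike" within 1.5 percentage points) (noon / spring / dawn / all alike)
* how much G is there at the end, in percent of the L charged: noon
* how much G is there at the end, in percent of the L charged: spring
* how much G is there at the end, in percent of the L charged: dawn

- I carry one quantity: the takeoff time τ, the time at which G passes 6 % of the charge, the crossing from seeding to self-growth, also called the end of the induction period. The north-west run passes that mark at 20.0 h, a reading that stands against a scatter of 1.5 percentage points.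
- Objection: that flask holds 2.9 M of L, and ours hold 2.1 M. The seed percentage per hour doesn't depend on the charge, if the seed step is L -> G, but growth per G goes with L. So I stretch τ by the charge ratio, and dawn gets τ = 27.6 h.
- Dawn's 15 h is about half of that, so I put dawn below 6 %.
- Objection: temperature. The south-west run still reads 0 % at 192 h, which gives a floor, not a value: 9.60 in speed across its span of temperature.
- Noon lies as far above dawn as spring lies below it, so, scaling the logarithm of speed with temperature, each gains at least 6.11. Noon's τ is then at most 4.52 h, and spring's at least 169 h.
- Objection: Arrhenius curves flatten when hot, so noon's ceiling is too low. But 15 h is 3.32 times that ceiling, which leaves room.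
- Objection: τ says when, not how much. L also pairs into X, so I commit to noon leading, above the last north-west reading of 56 % and short of the whole charge, with spring near zero.
- The forecast gives noon as leader, with noon 68 %, spring 0 % and dawn 2 %: “Noon should reach its plateau”.
- The flasks give noon 72.0 %, spring 0.0487 % and dawn 2.34 %, so noon leads.

    L + G → 2 G (k = 0.0837 M⁻¹ h⁻¹, Ea = 95.0 kJ mol⁻¹)
    L → G (k = 4.83 × 10⁻⁴ h⁻¹, Ea = 114 kJ mol⁻¹)
    2 L → X (k = 0.00537 M⁻¹ h⁻¹, Ea = 72.0 kJ mol⁻¹)
    (constants at 50 °C)

- Noon has come to rest: by 15.0 h it holds L 0 % and G 72.0 %, and at 150 h it still holds G 72.0 %. Its reading at 4.0 h, G 27.9 %, already stands past the mark, inside the ceiling of 4.52 h. Dawn hasn't come to rest: its τ of 27.6 h lies inside 150 h, and by then G has gone from 2.34 % to 56.8 %, with L at 0 %. Spring's floor of 169 h lies beyond 150 h, and at that time it holds L 62.6 % and G 1.12 %.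

The numbers in the tables are simulated from invented constants.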